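Remark: the target has no stereocentre, and the C3–C1' axis (one ortho substituent on ring B) rotates freely, so no step has to control configuration. Chromone numbering (O1, C2 … C8a; ring B primed) is used throughout.

## The problem

The target 17 is 3'-hydroxy-2',5,6,7-tetramethoxyisoflavone: a 4H-chromen-4-one with three contiguous methoxy groups on ring A (C5, C6, C7) beside a free C8–H, and a 3-hydroxy-2-methoxyphenyl ring B on C3. O1 and the carbonyl carbon C4 must be placed on adjacent ring-A carbons (C8a, C4a) with the carbonyl on the methoxy side, and the C3–C1' bond lies ortho to the 2'-methoxy group. Of five aryl–oxygen functions only one is a free phenol (C3', flanked by a methyl ether), and the molecule offers no handle for a selective demethylation. The C5 methoxy group is peri to C4=O and is cleaved by boron and aluminium Lewis acids through chelation, which argues against the classical acylation and deprotection reagents. C2 is a vinylogous ester carbon that hydroxide or amines open, and ring A is electron-rich enough to be attacked by electrophiles or oxidants at C8. The feature that makes the key step possible is in ring A: C8a (bearing O1) and C4a (bearing C4) are adjacent, C4a has the C5 methoxy group as its other neighbour and C8a has C8–H. This is the pattern produced when an oxygen nucleophile and an acyl electrophile add across the triple bond C4a≡C8a of a 3-alkoxybenzyne, the nucleophile going to the carbon remote from the alkoxy group. A second feature is that ring B is a 2,6-disubstituted anisole, so C1' and C3' map onto the two equivalent C–Br carbons of symmetrical 7.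

## Retrosynthesis

**C3'–O.** The phenol of 17 is traced to the aryl bromide 15 through boronate 16. A bromide is inert in every earlier step, so no protecting group is needed and the one free phenol is distinguished from the four methyl ethers by construction. The forward reaction must turn C–Br into C–OH without hydroxide, which would open the pyranone.

**O1–C8a, C4–C4a and O1–C2 (key step).** All three bonds are cut at once: 15 goes back to the ortho-silylaryl triflate 5 and the β-methoxyacrylic acid 12, through aryne 13 and hydroxyaryl ketone 14. The neighbouring cut, acylation of phenol 1 at C4–C4a, needs a Lewis acid beside the labile C5 methoxy group and a separate ring closure. Here both ring-A bonds and ring C form under fluoride, and the precursors are two monocyclic pieces. The forward reaction must add the carboxylate at the correct aryne terminus, transfer the acyl group to the neighbouring carbanion and close ring C by addition–elimination.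

**C2 carbon and the acid.** Acid 12 comes from ester 11 by saponification. Ester 11 comes from arylacetate 9 by cutting the bond between the α-carbon and the future C2, through formyl enolate 10. The one-carbon unit is thus installed on a simple ester before the rings are joined, and the alkene geometry is irrelevant downstream.

**C1'–CH2.** Ester 9 is cut at the aryl–CH2 bond to 7 and the zinc enolate 8 made from 6. The future C3–C1' bond is therefore formed as an unhindered sp2–sp3 coupling on a symmetrical arene, not as a late, ortho-hindered aryl–vinyl coupling on the chromone. The forward reaction must stop at mono-coupling.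

**Aryne precursor.** Triflate 5 is cut at C–Si and O–S to bromophenol 2 (through 3 and 4), and 2 at C–Br to phenol 1. The symmetry of 1 leaves only one possible bromination site, and that site becomes C4a.

## Roads not taken

Alternative 1: the deoxybenzoin route, which most chemists would draw first. The cut is C4–C4a followed by insertion of C2. In the forward direction 2-(3-(benzyloxy)-2-methoxyphenyl)acetic acid A1 would acylate 1 under BF3·Et2O to give deoxybenzoin A2, a formamide acetal or DMF/MsCl would close the ring to the O-benzyl isoflavone A3, and hydrogenolysis would finish. It is not longer than the chosen plan. It is set aside because ring A must pass through a hot Lewis acid twice, once with the new ketone chelating next to the methoxy group that becomes C5–OMe, and because A1 needs a protecting group that the same Lewis acid threatens. The chosen plan forms the same two ring-A bonds with fluoride and needs no protecting group.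

Alternative 2: Suzuki–Miyaura coupling at C3–C1'. 3-Iodo-5,6,7-trimethoxychromone A4 would be coupled with (3-(benzyloxy)-2-methoxyphenyl)boronic acid A5 to give A3. A4 needs three steps from 1 (Lewis-acid C-acetylation, enaminone formation, iodocyclisation with an electrophilic iodine source that can also attack C8). A5 needs its own protected, multi-step preparation. The coupling joins an ortho-substituted boronic acid to a base-sensitive iodochromone. The chosen plan makes this bond first, on simple arenes, and is shorter overall.

Alternative 3: oxidative 1,2-aryl shift of a chalcone. Acetophenone A6 and aldehyde A7 would give chalcone A8, Tl(NO3)3 in methanol would move ring B to give acetal A9, and acid would close this to A3. The route uses a stoichiometric toxic oxidant on an electron-rich 2'-hydroxychalcone, where aurone and flavone formation compete. It still needs the Lewis-acid acylation for A6 and a protected aldehyde, and it has more steps after the fragments are joined.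

Key step: step 6

## Route

Step 1
Reactants: 1 3,4,5-trimethoxyphenol
Product: 2 2-bromo-3,4,5-trimethoxyphenol
Conditions: NBS (1.0 equiv), CH2Cl2, −78 °C → 0 °C, dark
Reagents that add atoms: N-bromosuccinimide, O=C1CCC(=O)N1Br
Why: Electrophilic aromatic bromination; the only two free ring positions are equivalent, and one equivalent at low temperature should limit dibromination and quinone formation.

Step 2
Reactants: 2 2-bromo-3,4,5-trimethoxyphenol
Product: 5 3,4,5-trimethoxy-2-(trimethylsilyl)phenyl trifluoromethanesulfonate, via aryl trimethylsilyl ether 3 (not isolated), via lithium silylphenoxide 4 (not isolated)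
Conditions: HMDS, THF, 70 °C, then evaporation; n-BuLi (1.1 equiv), THF, −100 → −78 °C; Tf2O (1.2 equiv), −100 °C → rt
Reagents that add atoms: hexamethyldisilazane, C[Si](C)(C)N[Si](C)(C)C; trifluoromethanesulfonic anhydride, O=S(=O)(OS(=O)(=O)C(F)(F)F)C(F)(F)F
Why: O-silylation, bromine–lithium exchange and retro-Brook 1,3 O→C silyl shift put silicon on the former C–Br carbon and free the phenoxide for triflation; this is the standard sequence to ortho-silylaryl triflates.

Step 3
Reactants: 6 ethyl bromoacetate; 7 1,3-dibromo-2-methoxybenzene
Product: 9 ethyl 2-(3-bromo-2-methoxyphenyl)acetate, via Reformatsky reagent 8 (not isolated)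
Conditions: 6, Zn dust (TMSCl-activated), THF, rt; then 7 (3 equiv), Pd2(dba)3 (1.5 mol %), XPhos (6 mol %), THF, 60 °C
Reagents that add atoms: none
Why: Negishi-type coupling of a zinc ester enolate with an aryl bromide under neutral conditions; the two C–Br bonds of 7 are equivalent by symmetry and the excess of 7, which is recovered, should hold the reaction at mono-coupling.

Step 4
Reactants: 9 ethyl 2-(3-bromo-2-methoxyphenyl)acetate
Product: 11 ethyl (E)-2-(3-bromo-2-methoxyphenyl)-3-methoxyacrylate, via sodium formyl enolate 10 (not isolated)
Conditions: NaH (2.2 equiv), HCO2Et (5 equiv), THF/DMF, 0 °C → rt; then Me2SO4 (3 equiv), 0 °C → rt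
Reagents that add atoms: ethyl formate, CCOC=O; dimethyl sulfate, COS(=O)(=O)OC
Why: Crossed Claisen condensation (α-formylation) then O-methylation of the hard enolate oxygen, the usual way to β-methoxyacrylates; the E isomer is expected to predominate, but the geometry is erased in step 6.

Step 5
Reactants: 11 ethyl (E)-2-(3-bromo-2-methoxyphenyl)-3-methoxyacrylate
Product: 12 (E)-2-(3-bromo-2-methoxyphenyl)-3-methoxyacrylic acid
Conditions: LiOH·H2O (3 equiv), THF/MeOH/H2O, 40 °C; then cold 1 M HCl to pH 3
Reagents that add atoms: lithium hydroxide, [Li+].[OH-]
Why: Ester saponification; 2-aryl-3-methoxyacrylic acids are stable, isolable acids, and any conjugate exchange with methanol at the β-carbon is degenerate.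

Step 6
Reactants: 5 3,4,5-trimethoxy-2-(trimethylsilyl)phenyl trifluoromethanesulfonate; 12 (E)-2-(3-bromo-2-methoxyphenyl)-3-methoxyacrylic acid
Product: 15 3-(3-bromo-2-methoxyphenyl)-5,6,7-trimethoxy-4H-chromen-4-one, via 3,4,5-trimethoxybenzyne 13 (not isolated), via hydroxyaryl methoxyvinyl ketone 14 (not isolated)
Conditions: 12 (1 equiv), 5 (1.8 equiv), CsF (4 equiv), THF, 125 °C, sealed tube; aq. NH4Cl work-up
Reagents that add atoms: none
Why: Proposed new method: CsF removes the silyl group of 5 and triflate departs to give aryne 13, whose two termini become C8a and C4a; the carboxylate of 12 adds at the future C8a, the terminus remote from the methoxy group, because that methoxy group stabilises by induction the negative charge developing on the future C4a and also screens that carbon. The ortho carbanion then attacks the ester carbonyl through a four-membered alkoxide (4-exo-trig) that opens with C–O cleavage to the phenoxide of 14, so that O1–C8a and C4–C4a are both made. The closest known reaction type is this insertion of arynes into the C–O bond of carboxylic acids to give ortho-hydroxyaryl ketones, including the variant in which an α,β-unsaturated acid closes in the same flask by oxa-Michael addition to a chroman-4-one; an α-aryl-β-alkoxyacrylic acid and closure by addition–elimination to a chromone have not been shown. Ring C closes by 6-endo-trig attack of the phenoxide oxygen on the β-carbon of the β-methoxy enone of 14, and the resulting enolate expels methoxide (E1cB), which gives the pyranone at its final oxidation level. No stereocentre is formed and the alkene geometry of 12 is lost, so either isomer serves. Three selectivities are needed: the regiochemistry on 13, secured by the methoxy group beside the triple bond (the other sense would give the 6,7,8-trimethoxy isomer); acyl transfer in preference to protonation of the carbanion, favoured by the aprotic medium, the slow release of 13 by sparingly soluble CsF and the absence of α-hydrogens in 12; and attack on the carbonyl carbon in preference to the β-carbon (which would lead to a 3-arylcoumarin), favoured because the four-centre acyl transfer starts from the preferred Z conformer of the aryl ester while the conjugate mode needs the disfavoured E conformer. The aryl bromide, the methyl ethers and the chromone product are inert to CsF and to 13.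

Step 7
Reactants: 15 3-(3-bromo-2-methoxyphenyl)-5,6,7-trimethoxy-4H-chromen-4-one
Product: 17 3-(3-hydroxy-2-methoxyphenyl)-5,6,7-trimethoxy-4H-chromen-4-one, via aryl pinacol boronate 16 (not isolated)
Conditions: B2pin2 (1.3 equiv), PdCl2(dppf) (5 mol %), KOAc (3 equiv), 1,4-dioxane, 90 °C; then THF, 30% aq. H2O2, 0 °C → rt; Na2S2O3 quench
Reagents that add atoms: hydrogen peroxide, OO
Why: Miyaura borylation followed by oxidation of the C–B bond (1,2-shift of the aryl group from boron to oxygen), which fixes the hydroxyl at C3'; acetate and near-neutral peroxide should spare the pyranone that hydroxide would open.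

## Compound list

1 | 3,4,5-trimethoxyphenol | COc1cc(O)cc(OC)c1OC | starting material
2 | 2-bromo-3,4,5-trimethoxyphenol | COc1cc(O)c(Br)c(OC)c1OC | intermediate
3 | (2-bromo-3,4,5-trimethoxyphenoxy)trimethylsilane | COc1cc(O[Si](C)(C)C)c(Br)c(OC)c1OC | intermediate (not isolated)
4 | lithium 3,4,5-trimethoxy-2-(trimethylsilyl)phenoxide | [Li+].[O-]c1cc(OC)c(OC)c(OC)c1[Si](C)(C)C | intermediate (not isolated)
5 | 3,4,5-trimethoxy-2-(trimethylsilyl)phenyl trifluoromethanesulfonate | COc1cc(OS(=O)(=O)C(F)(F)F)c([Si](C)(C)C)c(OC)c1OC | intermediate
6 | ethyl bromoacetate | CCOC(=O)CBr | starting material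
7 | 1,3-dibromo-2-methoxybenzene (2,6-dibromoanisole) | COc1c(Br)cccc1Br | starting material
8 | (2-ethoxy-2-oxoethyl)zinc bromide | CCOC(=O)C[Zn]Br | intermediate (not isolated)
9 | ethyl 2-(3-bromo-2-methoxyphenyl)acetate | CCOC(=O)Cc1cccc(Br)c1OC | intermediate
10 | sodium (E)-2-(3-bromo-2-methoxyphenyl)-3-ethoxy-3-oxoprop-1-en-1-olate | [Na+].[O-]/C=C(/C(=O)OCC)c1cccc(Br)c1OC | intermediate (not isolated)
11 | ethyl (E)-2-(3-bromo-2-methoxyphenyl)-3-methoxyacrylate | CO/C=C(/C(=O)OCC)c1cccc(Br)c1OC | intermediate
12 | (E)-2-(3-bromo-2-methoxyphenyl)-3-methoxyacrylic acid | CO/C=C(/C(=O)O)c1cccc(Br)c1OC | intermediate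
13 | 3,4,5-trimethoxybenzyne (1,2-didehydro-3,4,5-trimethoxybenzene) | COC1=CC#CC(OC)=C1OC | intermediate (not isolated)
14 | (E)-2-(3-bromo-2-methoxyphenyl)-1-(2-hydroxy-4,5,6-trimethoxyphenyl)-3-methoxyprop-2-en-1-one (formed as its cesium phenoxide) | CO/C=C(/C(=O)c1c(O)cc(OC)c(OC)c1OC)c1cccc(Br)c1OC | intermediate (not isolated)
15 | 3-(3-bromo-2-methoxyphenyl)-5,6,7-trimethoxy-4H-chromen-4-one | COc1cc2occ(-c3cccc(Br)c3OC)c(=O)c2c(OC)c1OC | intermediate
16 | 5,6,7-trimethoxy-3-[2-methoxy-3-(4,4,5,5-tetramethyl-1,3,2-dioxaborolan-2-yl)phenyl]-4H-chromen-4-one | COc1cc2occ(-c3cccc(B4OC(C)(C)C(C)(C)O4)c3OC)c(=O)c2c(OC)c1OC | intermediate (not isolated)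
17 | 3-(3-hydroxy-2-methoxyphenyl)-5,6,7-trimethoxy-4H-chromen-4-one | COc1cc2occ(-c3cccc(O)c3OC)c(=O)c2c(OC)c1OC | target

## Step count and risks

Total step count: 7. Longest linear sequence: 5 steps (steps 3, 4, 5, 6, 7, from 6 and 7); the other branch is steps 1, 2, 6, 7.

Least certain steps:

**Step 6 (key step, proposed new method).** The most likely failure is protonation of the ortho carbanion before acyl transfer, which would stop at simple O-arylation of the acid. The carbonyl of a β-methoxyacrylate is a vinylogous carbonate and a weaker electrophile than the ester carbonyls of the known insertions. Conjugate attack of the carbanion at the β-carbon and consumption of the aryne by released methoxide are further risks. The fallback uses known chemistry, sets out from 9 and 5 and returns at 15. Saponification of 9 would give 2-(3-bromo-2-methoxyphenyl)acetic acid F1. The established aryne insertion into the C–O bond of a simple carboxylic acid (5, CsF, THF, 125 °C) would give 2-(3-bromo-2-methoxyphenyl)-1-(2-hydroxy-4,5,6-trimethoxyphenyl)ethan-1-one F2. Heating F2 with DMF dimethyl acetal would give (E)-2-(3-bromo-2-methoxyphenyl)-3-(dimethylamino)-1-(2-hydroxy-4,5,6-trimethoxyphenyl)prop-2-en-1-one F3, which closes with loss of dimethylamine to 15. The C2 carbon is thus brought in after the aryne step instead of before it.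

**Step 7.** Protodeboronation or reduction of the C–Br bond would give the 3'-deoxy compound, and nucleophilic peroxide could attack C2 of the pyranone. The fallback sets out from 15 and returns at 17 by direct C–O coupling instead of C–B oxidation. Coupling of 15 with (E)-benzaldoxime as hydroxide surrogate (Pd2(dba)3, tBuBrettPhos, Cs2CO3, DMF, 80 °C) would give (E)-benzaldehyde O-[2-methoxy-3-(5,6,7-trimethoxy-4-oxo-4H-chromen-3-yl)phenyl]oxime F4, which fragments under the same base to benzonitrile and the phenoxide of 17.

**Step 3.** A second coupling at the remaining C–Br bond, or reduction of it, would erode the mono-coupled ester, since the product is about as reactive as 7. The fallback sets out from 7 and returns at 12, bypassing steps 4 and 5. Mono-functionalisation is decided by a stoichiometric halogen–magnesium exchange, which should stop after one exchange. Treatment of 7 with iPrMgCl·LiCl (THF, −15 °C) would give (3-bromo-2-methoxyphenyl)magnesium chloride F5, and ZnCl2 would convert it into (3-bromo-2-methoxyphenyl)zinc chloride F6. Negishi coupling (Pd(PPh3)4, THF, rt) with methyl (Z)-2-iodo-3-methoxyacrylate F7, made from commercial methyl (E)-3-methoxyacrylate with N-iodosuccinimide/AcOH then Et3N, would give methyl (E)-2-(3-bromo-2-methoxyphenyl)-3-methoxyacrylate F8. Saponification of F8 with LiOH gives 12.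

**Step 2.** The O→C silyl shift may be incomplete on the aryllithium flanked by a methoxy group, and the hindered phenoxide may triflate slowly, so that silicon-free triflate forms. The fallback sets out from 1 and returns at 5, making the C–Si bond by directed ortho-metalation instead of anionic migration, and it also avoids step 1. Isopropyl isocyanate/Et3N would give 3,4,5-trimethoxyphenyl N-isopropylcarbamate F9. N-Silylation in the flask (TBSOTf, TMEDA), lithiation with n-BuLi at −78 °C at the position between carbamate and methoxy group, and a TMSCl quench would give 3,4,5-trimethoxy-2-(trimethylsilyl)phenyl N-isopropylcarbamate F10. Et2NH/DBU (MeCN, 40 °C) would cleave the carbamate to 3,4,5-trimethoxy-2-(trimethylsilyl)phenol F11, which is triflated in the same flask with PhNTf2 to 5.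

## Further compounds

F1 | step 6 | 2-(3-bromo-2-methoxyphenyl)acetic acid | COc1c(Br)cccc1CC(=O)O
F2 | step 6 | 2-(3-bromo-2-methoxyphenyl)-1-(2-hydroxy-4,5,6-trimethoxyphenyl)ethan-1-one | COc1cc(O)c(C(=O)Cc2cccc(Br)c2OC)c(OC)c1OC
F3 | step 6 | (E)-2-(3-bromo-2-methoxyphenyl)-3-(dimethylamino)-1-(2-hydroxy-4,5,6-trimethoxyphenyl)prop-2-en-1-one | CN(C)/C=C(/C(=O)c1c(O)cc(OC)c(OC)c1OC)c1cccc(Br)c1OC
F4 | step 7 | (E)-benzaldehyde O-[2-methoxy-3-(5,6,7-trimethoxy-4-oxo-4H-chromen-3-yl)phenyl]oxime | COc1cc2occ(-c3cccc(O/N=C/c4ccccc4)c3OC)c(=O)c2c(OC)c1OC
F5 | step 3 | (3-bromo-2-methoxyphenyl)magnesium chloride | COc1c(Br)cccc1[Mg]Cl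
F6 | step 3 | (3-bromo-2-methoxyphenyl)zinc chloride | COc1c(Br)cccc1[Zn]Cl
F7 | step 3 | methyl (Z)-2-iodo-3-methoxyacrylate | CO/C=C(\I)C(=O)OC
F8 | step 3 | methyl (E)-2-(3-bromo-2-methoxyphenyl)-3-methoxyacrylate | CO/C=C(/C(=O)OC)c1cccc(Br)c1OC
F9 | step 2 | 3,4,5-trimethoxyphenyl N-isopropylcarbamate | COc1cc(OC(=O)NC(C)C)cc(OC)c1OC
F10 | step 2 | 3,4,5-trimethoxy-2-(trimethylsilyl)phenyl N-isopropylcarbamate | COc1cc(OC(=O)NC(C)C)c([Si](C)(C)C)c(OC)c1OC
F11 | step 2 | 3,4,5-trimethoxy-2-(trimethylsilyl)phenol | COc1cc(O)c([Si](C)(C)C)c(OC)c1OC
A1 | alternative 1 | 2-(3-(benzyloxy)-2-methoxyphenyl)acetic acid | COc1c(OCc2ccccc2)cccc1CC(=O)O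
A2 | alternative 1 | 2-(3-(benzyloxy)-2-methoxyphenyl)-1-(2-hydroxy-4,5,6-trimethoxyphenyl)ethan-1-one | COc1cc(O)c(C(=O)Cc2cccc(OCc3ccccc3)c2OC)c(OC)c1OC
A3 | alternative 1 | 3-(3-(benzyloxy)-2-methoxyphenyl)-5,6,7-trimethoxy-4H-chromen-4-one | COc1cc2occ(-c3cccc(OCc4ccccc4)c3OC)c(=O)c2c(OC)c1OC
A4 | alternative 2 | 3-iodo-5,6,7-trimethoxy-4H-chromen-4-one | COc1cc2occ(I)c(=O)c2c(OC)c1OC
A5 | alternative 2 | (3-(benzyloxy)-2-methoxyphenyl)boronic acid | COc1c(OCc2ccccc2)cccc1B(O)O
A6 | alternative 3 | 1-(2-hydroxy-4,5,6-trimethoxyphenyl)ethan-1-one | CC(=O)c1c(O)cc(OC)c(OC)c1OC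
A7 | alternative 3 | 3-(benzyloxy)-2-methoxybenzaldehyde | COc1c(OCc2ccccc2)cccc1C=O
A8 | alternative 3 | (E)-3-(3-(benzyloxy)-2-methoxyphenyl)-1-(2-hydroxy-4,5,6-trimethoxyphenyl)prop-2-en-1-one | COc1cc(O)c(C(=O)/C=C/c2cccc(OCc3ccccc3)c2OC)c(OC)c1OC
A9 | alternative 3 | 2-(3-(benzyloxy)-2-methoxyphenyl)-1-(2-hydroxy-4,5,6-trimethoxyphenyl)-3,3-dimethoxypropan-1-one (racemic) | COC(OC)C(C(=O)c1c(O)cc(OC)c(OC)c1OC)c1cccc(OCc2ccccc2)c1OC
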